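# Mollicellin A: ring A by vinylketene–ynol ether benzannulation on a preformed ring C/D unit

Rings: A = formyl-bearing benzene, B = seven-membered lactone/ether ring, C = second benzene, D = dimethyldihydropyranone. Rings C/D are numbered as a chroman-4-one (O1, C2, C3, C4, C4a, C5–C8, C8a). Ring A carbons are named by their substituents.

Compound numbers: 1 orcinol; 2 hydroxyquinone; 3 methylbenzenetriol; 4 3-methylbut-2-enoic acid; 5 catechol chromanone; 6 its 7-O-allyl ether; 7 silyloxyacetaldehyde; 8 dibromoalkene; 9 bromo enol ether; 10 ynol ether; 11 allyl acetoacetate; 12 allyl diazoacetoacetate; 13 allyl diazoacetate; 14 methacrolein; 15 hydroxy diazo ester; 16 diazo ketoester; 17 vinylketene; 18 vinylcyclobutenone; 19 dienylketene; 20 benzannulation product; 21 hydroxy acid; 22 depsidone silyl ether; 23 benzylic alcohol; 24 mollicellin A.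

## Analysis of the target

Mollicellin A (24) is a tetracyclic depsidone. Ring A carries, in order, CH3, H, OH, CHO, the diaryl ether oxygen and the lactone carbonyl. Ring B holds that ether oxygen and an aryl ester. Ring C carries the ester oxygen (C7), H (C8), the pyran oxygen (C8a), the ketone carbon (C4a), CH3 (C5) and the ether oxygen (C6), and ring D is a 2,2-dimethyl-2,3-dihydropyran-4-one. There is no stereocentre, since the only sp3 ring carbons are the CH2 and C(CH3)2 of ring D, so the problem is one of regiochemistry and chemoselectivity. The sensitive groups are the aryl ester of ring B (opened by hydroxide, alkoxides and amines), the salicylaldehyde unit of ring A, and the chromanone, which opens by retro-oxa-Michael reaction under strong base and absorbs UV light. The synthesis is hard for two reasons. The ether oxygen is flanked by four ortho substituents (CHO and the carboxyl carbon on ring A, CH3 and the ester oxygen on ring C), which makes coupling of two finished arenes unattractive. Ring A also carries five contiguous substituents with three carbon groups at three oxidation levels, which electrophilic substitution cannot place reliably. The strategy rests on the ring A pattern: the OH-bearing carbon and the ether-bearing carbon are 1,3-related with the CHO-bearing carbon between them, and the carboxyl-bearing carbon is para to the OH and next to the CH3-bearing carbon. This is the pattern formed when a vinylketene (supplying C–OH, the carboxyl-bearing carbon, the CH3-bearing carbon and CH) combines with an alkynyl ether (supplying the ether carbon and the CHO-bearing carbon). The hindered oxygen can therefore be attached to ring C as an ynol ether before ring A exists.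

## Retrosynthetic reasoning

**24 back to 22.** The formyl group is taken back to the hydroxymethyl group of 23 and then to the silyl ether 22. A free aldehyde would not survive ketene chemistry, amine-scavenged deallylation or carboxyl activation, whereas a CH2O–silyl group is inert to all three. The forward steps are a silyl ether cleavage that spares the aryl lactone and a benzylic oxidation that stops at the aldehyde.

**22 back to 20.** The acyl C–O bond of ring B is cut, giving the hydroxy acid 21. The aryl ester is the most fragile bond of the target, so it is made after all base and amine steps. In 21 the diaryl ether holds the ring A carboxyl and the ring C 7-hydroxyl in a seven-membered relationship, so the closure is intramolecular, while the ring A hydroxyl (para to the carboxyl) can react only between molecules. Compound 21 comes from 20 by removing one allyl ester and one allyl ether in a single operation.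

**20 back to 10 and 16 (key disconnection).** Three C–C bonds of ring A are cut: C(OH)–C(CH2O), C(OAr)–C(CO2R) and C(OH)–CH. This splits 20 into the ynol ether 10 and the vinylketene 17, which is generated from the diazo ketoester 16 by Wolff rearrangement. The cut is made here because it removes the tetra-ortho-substituted diaryl ether as a coupling problem and places all six ring A positions in one event, with regiochemistry fixed by the polarity of the two partners. The forward reaction must pass through the vinylcyclobutenone 18 and the dienylketene 19 and close ring A by electrocyclisation.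

**10 back to 6 and 8.** The C(sp)–O bond is cut. The oxygen comes from the one free phenol of 6 and the three-carbon chain from the dibromoalkene 8, through the bromo enol ether 9. Compound 8 comes from aldehyde 7 by dibromo-olefination. The forward steps are a copper-catalysed vinylic C–O coupling on a phenol with two ortho substituents, then a dehydrobromination.

**6 back to 1 and 4.** The allyl group of 6 is removed to give catechol 5; its two hydroxyls differ enough in acidity and hindrance to be told apart. Ring D of 5 is cut at the aryl–acyl bond and the O1–C2 bond, giving triol 3 and acid 4. Triol 3 comes from symmetric 1 through hydroxyquinone 2, which places the third oxygen next to the methyl group without ambiguity.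

**16 back to 13 and 14.** The bond between the diazo carbon and the ketone carbon is cut, giving diazoacetate 13 and aldehyde 14 through the hydroxy diazo ester 15. Compound 13 comes from 11 through 12. A diazo-transfer route would pass through a doubly activated vinyl ketone that polymerises readily; the aldol–oxidation route avoids it.

## Alternatives that were turned down

**Alternative 1: oxygen insertion into a xanthone.**
- Disconnection: both C–O bonds of the ester are traced back to the carbonyl of xanthone A1, so ring B comes from a six-membered pyranone.
- Forward key step: (CF3SO2)2O turns the xanthone carbonyl into a 9-triflyloxyxanthylium ion, Me3SiOOSiMe3 adds at C9, and a Criegee-type shift moves the ring C carbon from C9 to oxygen, giving depsidone core A2.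
- For: xanthones are easy to assemble, the hindered ether is in place before ring B becomes seven-membered, and no lactonisation of a hindered acid is needed. On the formation of ring B this alternative is as strong as or stronger than the chosen route.
- Against: two aryl groups can migrate and only electronics decide between them. The chromanone carbonyl sits para to the ring C carbon that must migrate, so ring D cannot be present, and A2 accordingly lacks ring D and the one-carbon substituent of ring A. Ring D annulation in strong acid and ring A formylation would then be done on the lactone, each with two possible sites, after removal of the carbonate and the methyl ether.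
- Comparison: the chosen strategy gives up the rearrangement in exchange for a ring A that arrives fully substituted and a ring D carried from the start, so no electrophilic substitution follows the key step.

**Alternative 2: silicon-tethered triyne cyclotrimerisation.**
- Disconnection: ring A is cut into three alkynes at ether carbon–carboxyl carbon, methyl carbon–CH and silicon-bearing carbon–CH2O carbon, leading to triyne A3.
- Forward key step: RhCl(PPh3)3 trimerises A3 to A4, closing ring A, ring B and a temporary oxasilole in one step.
- For: it is more convergent than the chosen route in the key step, every regiochemical question is settled by tethers, the ester is made on an unhindered alkynoic acid, and ring B needs no lactonisation. On these points it is stronger.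
- Against: A3 puts a base-made ynol ether and a base-labile alkynoate on neighbouring oxygens and carries an ethynylsilyl ether that neither base nor fluoride tolerates. The cyclisation must join an electron-rich and an electron-poor alkyne across a seven-membered tether. The ring A hydroxyl must then come from Tamao–Fleming oxidation of a hindered aryl–silicon bond with basic peroxide next to the aryl lactone.
- Comparison: the chosen strategy uses two separately made partners, and the hydroxyl comes directly from the ketene carbonyl with no C–Si oxidation.

**Alternative 3: ring A as a cyclohexanedione.**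
- Disconnection: the ether C–O bond on ring A is cut and ring A is taken back to the dihydro level, giving ester A5 (a ring C ester of a methylcyclohexanedione carboxylic acid).
- Forward key step: TsOH with water removal condenses the free ring C phenol with the ketone next to the ester-bearing carbon, closing ring B as the vinylogous ester A6; aromatisation and formylation follow.
- For: the hindered ether is made by condensation and not by coupling, the materials are cheap, and no diazo compound or light is needed. On operational simplicity and on precedent for each reaction type it is stronger.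
- Against: A5 is an aryl β-keto ester, which on heating with acid can lose the phenol through an acylketene or undergo Pechmann-type C–C condensation at C8 of ring C. Phenols are poor partners for vinylogous ester formation. Ring A must then be dehydrogenated in the presence of the chromanone CH2–C=O and formylated with two open ortho positions. The stereocentres of A6 have no value.
- Comparison: the chosen strategy delivers ring A aromatic, with the formyl carbon in place one oxidation short of the target.

Key step: step 9

## Route

Remark on the chemistry: 2-diazo-3-oxo esters are taken to absorb weakly up to about 400 nm, beyond the absorption of the chromanone, so a 390 nm diode is specified for step 9.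

Step 1
Reactants: 1 orcinol (5-methylbenzene-1,3-diol)
Product: 3 6-methylbenzene-1,2,4-triol, via hydroxyquinone 2 (not isolated)
Conditions: (KSO3)2NO (2.2 equiv), KH2PO4, H2O, 0 °C to rt; then Na2S2O4, H2O/EtOAc, rt, argon
Reagents that add atoms: potassium nitrosodisulfonate, [O]N(S(=O)(=O)[O-])S(=O)(=O)[O-].[K+].[K+]
Why: Teuber oxidation: the nitroxide forms the phenoxyl radical and a second equivalent delivers oxygen to the free para carbon (the same carbon for either hydroxyl of symmetric 1), giving the hydroxy-para-quinone 2; dithionite then reduces it to the hydroquinone, so the new oxygen sits next to the methyl group without ambiguity. The triol is air-sensitive and is used at once.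

Step 2
Reactants: 3 6-methylbenzene-1,2,4-triol; 4 3-methylbut-2-enoic acid
Product: 5 6,7-dihydroxy-2,2,5-trimethylchroman-4-one
Conditions: P2O5/MeSO3H (1:10), 70 °C, argon
Reagents that add atoms: none
Why: Friedel–Crafts acylation by activated 4 is expected at the ring carbon ortho to the C4 hydroxyl and para to the C2 hydroxyl of 3 (the site that 1,2,4-trioxygenated and resorcinol-type phenols acylate, not the carbon between two hydroxyls); the only hydroxyl ortho to the new enone then closes ring D by oxa-Michael addition (chromanone annulation).

Step 3
Reactants: 5 6,7-dihydroxy-2,2,5-trimethylchroman-4-one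
Product: 6 7-(allyloxy)-6-hydroxy-2,2,5-trimethylchroman-4-one
Conditions: allyl bromide (1.05 equiv), KHCO3, DMF, rt
Reagents that add atoms: allyl bromide, C=CCBr
Why: Williamson etherification under a weak base: the C7 hydroxyl is para to the C4 carbonyl (a vinylogous acid) and unhindered, whereas the C6 hydroxyl is meta to it and flanked by the C5 methyl group, so one equivalent of halide should alkylate C7–OH only.

Step 4
Reactants: 7 (tert-butyldimethylsilyloxy)acetaldehyde
Product: 8 tert-butyl[(3,3-dibromoprop-2-en-1-yl)oxy]dimethylsilane
Conditions: CBr4, PPh3, CH2Cl2, 0 °C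
Reagents that add atoms: carbon tetrabromide, BrC(Br)(Br)Br
Why: Ramirez dibromo-olefination (first stage of the Corey–Fuchs sequence) of an aliphatic aldehyde; the silyl ether is inert to the neutral ylide.

Step 5
Reactants: 6 7-(allyloxy)-6-hydroxy-2,2,5-trimethylchroman-4-one; 8 tert-butyl[(3,3-dibromoprop-2-en-1-yl)oxy]dimethylsilane
Product: 9 7-(allyloxy)-6-{[(Z)-1-bromo-3-(tert-butyldimethylsilyloxy)prop-1-en-1-yl]oxy}-2,2,5-trimethylchroman-4-one
Conditions: 8 (1.5 equiv), CuI (10 mol %), 2,2'-bipyridine (20 mol %), K3PO4, toluene, 110 °C
Reagents that add atoms: none
Why: Ullmann-type copper-catalysed vinylic C–O coupling of a phenol with a 1,1-dibromoalkene: the less hindered bromine, trans to the chain, is replaced, so the aryloxy group ends trans to CH2OTBS and the remaining bromine is anti to the vinylic hydrogen; the excess of 8 suppresses a second substitution to the ketene acetal.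

Step 6
Reactants: 9 7-(allyloxy)-6-{[(Z)-1-bromo-3-(tert-butyldimethylsilyloxy)prop-1-en-1-yl]oxy}-2,2,5-trimethylchroman-4-one
Product: 10 7-(allyloxy)-6-{[3-(tert-butyldimethylsilyloxy)prop-1-yn-1-yl]oxy}-2,2,5-trimethylchroman-4-one
Conditions: KOt-Bu (2.5 equiv), THF, 0 °C; then pH 7 phosphate buffer, NaHCO3 (aq) wash
Reagents that add atoms: none
Why: Anti-periplanar E2 dehydrobromination of the 1-bromo enol ether gives the aryl ynol ether; the chromanone is carried as its enolate (hence more than two equivalents of base) and is returned on the buffered quench, the mildly basic wash reclosing any ring D opened by retro-oxa-Michael reaction. The product is purified on base-washed silica and used promptly.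

Step 7
Reactants: 11 allyl acetoacetate
Product: 13 allyl diazoacetate, via diazoacetoacetate 12 (not isolated)
Conditions: 4-acetamidobenzenesulfonyl azide, Et3N, MeCN, 0 °C to rt; then LiOH, H2O, rt
Reagents that add atoms: 4-acetamidobenzenesulfonyl azide, CC(=O)Nc1ccc(cc1)S(=O)(=O)N=[N+]=[N-]
Why: Regitz diazo transfer to the 1,3-dicarbonyl compound followed by hydroxide-induced cleavage of the acetyl group is the standard entry to diazoacetates; the ketone carbonyl is attacked much faster than the allyl ester under dilute cold base.

Step 8
Reactants: 13 allyl diazoacetate; 14 methacrolein (2-methylprop-2-enal)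
Product: 16 allyl 2-diazo-4-methyl-3-oxopent-4-enoate, via hydroxy diazo ester 15 (not isolated)
Conditions: 14 (2 equiv), DBU (20 mol %), DMSO, rt; then 2-iodoxybenzoic acid (IBX), rt
Reagents that add atoms: none
Why: Amidine-catalysed aldol-type 1,2-addition of the diazoacetate carbanion to the aldehyde gives the allylic alcohol 15 (racemic, the stereocentre is lost at once), which IBX oxidises to the ketone without touching the diazo group.

Step 9
Reactants: 10 7-(allyloxy)-6-{[3-(tert-butyldimethylsilyloxy)prop-1-yn-1-yl]oxy}-2,2,5-trimethylchroman-4-one; 16 allyl 2-diazo-4-methyl-3-oxopent-4-enoate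
Product: 20 allyl 2-[(7-allyloxy-2,2,5-trimethyl-4-oxochroman-6-yl)oxy]-3-[(tert-butyldimethylsilyloxy)methyl]-4-hydroxy-6-methylbenzoate, via vinylketene 17 (not isolated), via vinylcyclobutenone 18 (not isolated), via dienylketene 19 (not isolated)
Conditions: 16 (2 equiv, slow addition), hν (390 nm LED), ClCH2CH2Cl (degassed), rt; then 80 °C
Reagents that add atoms: none
Why: Proposed new method: irradiation of 16 at a wavelength absorbed only by the diazo chromophore should expel N2 with Wolff migration of the isopropenyl group to give the ester-bearing vinylketene 17; the electron-rich alkyne of 10 should attack the ketene carbonyl carbon through its β-carbon (the one bearing CH2OTBS), and collapse of the zwitterion through carbon gives the vinylcyclobutenone 18 in a stepwise (2+2) addition. At 80 °C 18 should open reversibly, by conrotatory four-electron cleavage of the bond between its carbonyl and quaternary carbons, to the dienylketene 19, and the isomer with the isopropenyl group cis to the ketene closes ring A by thermal disrotatory six-electron electrocyclisation between the ketene carbon and the CH2 terminus, after which enolisation gives the phenol 20. The closest known reaction type is the Danheiser benzannulation of vinylketenes, made by photochemical Wolff rearrangement of unsaturated α-diazo ketones, with alkoxy- and siloxyalkynes; what has not been shown is a vinylketene with an ester on its α-carbon, made from a 2-diazo-3-oxo ester. Ring A is therefore closed by six-electron electrocyclisation after a four-membered ring has been formed and opened, and no stereocentre is created (the quaternary centre of 18 is racemic and disappears). The regiochemistry needed (OH and OAr meta, CH2OTBS between them, ester para to OH) follows from the polarity of the partners, alkyne β-carbon to ketene carbonyl carbon. Beyond this the step needs carbon to win over oxygen at two points: at the zwitterion, against hetero-(4+2) closure through the ester carbonyl oxygen to a 4-pyranone, and at 19, against capture of the ketene by the ester oxygen to a 2-pyranone. What should secure this is the low basicity of an ester carbonyl compared with a ketone, the reversible opening of 18, and slow addition of 16, which keeps the ketene concentration low; heating only after irradiation keeps the new phenol away from the ketene.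

Step 10
Reactants: 20 allyl 2-[(7-allyloxy-2,2,5-trimethyl-4-oxochroman-6-yl)oxy]-3-[(tert-butyldimethylsilyloxy)methyl]-4-hydroxy-6-methylbenzoate
Product: 21 3-[(tert-butyldimethylsilyloxy)methyl]-4-hydroxy-2-[(7-hydroxy-2,2,5-trimethyl-4-oxochroman-6-yl)oxy]-6-methylbenzoic acid
Conditions: Pd(PPh3)4 (5 mol %), morpholine, THF, rt
Reagents that add atoms: none
Why: Tsuji–Trost deallylation: zerovalent palladium ionises both the allyl ester and the allyl aryl ether to π-allyl complexes that morpholine captures irreversibly; silyl ether, ketone and phenol are untouched.

Step 11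
Reactants: 21 3-[(tert-butyldimethylsilyloxy)methyl]-4-hydroxy-2-[(7-hydroxy-2,2,5-trimethyl-4-oxochroman-6-yl)oxy]-6-methylbenzoic acid
Product: 22 depsidone silyl ether (mollicellin A skeleton with CH2OTBS in place of CHO; lactone between the ring A carboxyl and the ring C 7-oxygen)
Conditions: DCC, DMAP (cat.), CH2Cl2 (0.005 M, slow addition of 21), rt
Reagents that add atoms: none
Why: Steglich-type lactonisation: the activated acyl group of the hindered benzoic acid is captured by the ring C 7-hydroxyl, which the diaryl ether holds in a seven-membered relationship, closing ring B by acyl substitution; the ring A hydroxyl is para to the carboxyl and can react only between molecules, which high dilution suppresses.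

Step 12
Reactants: 22 depsidone silyl ether
Product: 23 benzylic alcohol (mollicellin A with CH2OH in place of CHO)
Conditions: HF·pyridine, pyridine/THF, 0 °C
Reagents that add atoms: none
Why: Fluoride cleavage of the primary silyl ether under buffered, weakly acidic conditions, chosen because basic fluoride or alkoxide would open the aryl lactone.

Step 13
Reactants: 23 benzylic alcohol
Product: 24 mollicellin A
Conditions: MnO2 (activated, excess), CH2Cl2, rt
Reagents that add atoms: none
Why: MnO2 oxidises benzylic alcohols selectively and stops at the aldehyde, here stabilised by the hydrogen bond to the neighbouring phenol; no other oxidisable alcohol is present.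

## Compound list

1 | orcinol (5-methylbenzene-1,3-diol) | Cc1cc(O)cc(O)c1 | starting material
2 | 2-hydroxy-6-methyl-1,4-benzoquinone (not isolated) | O=C1C(O)=CC(=O)C=C1C | intermediate
3 | 6-methylbenzene-1,2,4-triol | Cc1cc(O)cc(O)c1O | intermediate
4 | 3-methylbut-2-enoic acid | CC(C)=CC(=O)O | starting material
5 | 6,7-dihydroxy-2,2,5-trimethylchroman-4-one | Cc1c(O)c(O)cc2OC(C)(C)CC(=O)c12 | intermediate
6 | 7-(allyloxy)-6-hydroxy-2,2,5-trimethylchroman-4-one | Cc1c(O)c(OCC=C)cc2OC(C)(C)CC(=O)c12 | intermediate
7 | (tert-butyldimethylsilyloxy)acetaldehyde | CC(C)(C)[Si](C)(C)OCC=O | starting material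
8 | tert-butyl[(3,3-dibromoprop-2-en-1-yl)oxy]dimethylsilane | CC(C)(C)[Si](C)(C)OCC=C(Br)Br | intermediate
9 | 7-(allyloxy)-6-{[(Z)-1-bromo-3-(tert-butyldimethylsilyloxy)prop-1-en-1-yl]oxy}-2,2,5-trimethylchroman-4-one | CC(C)(C)[Si](C)(C)OC/C=C(\Br)Oc1c(OCC=C)cc2OC(C)(C)CC(=O)c2c1C | intermediate
10 | 7-(allyloxy)-6-{[3-(tert-butyldimethylsilyloxy)prop-1-yn-1-yl]oxy}-2,2,5-trimethylchroman-4-one | CC(C)(C)[Si](C)(C)OCC#COc1c(OCC=C)cc2OC(C)(C)CC(=O)c2c1C | intermediate
11 | allyl acetoacetate (allyl 3-oxobutanoate) | CC(=O)CC(=O)OCC=C | starting material
12 | allyl 2-diazo-3-oxobutanoate (not isolated) | CC(=O)C(=[N+]=[N-])C(=O)OCC=C | intermediate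
13 | allyl diazoacetate | [N-]=[N+]=CC(=O)OCC=C | intermediate
14 | methacrolein (2-methylprop-2-enal) | CC(=C)C=O | starting material
15 | allyl 2-diazo-3-hydroxy-4-methylpent-4-enoate (racemic, not isolated) | C=CCOC(=O)C(=[N+]=[N-])C(O)C(C)=C | intermediate
16 | allyl 2-diazo-4-methyl-3-oxopent-4-enoate | C=CCOC(=O)C(=[N+]=[N-])C(=O)C(C)=C | intermediate
17 | allyl 3-methyl-2-(oxomethylidene)but-3-enoate (vinylketene, not isolated) | C=CCOC(=O)C(=C=O)C(C)=C | intermediate
18 | allyl 3-[(7-allyloxy-2,2,5-trimethyl-4-oxochroman-6-yl)oxy]-2-[(tert-butyldimethylsilyloxy)methyl]-4-oxo-1-(prop-1-en-2-yl)cyclobut-2-ene-1-carboxylate (racemic, not isolated) | C=CCOC(=O)C1(C(C)=C)C(=O)C(CO[Si](C)(C)C(C)(C)C)=C1Oc1c(OCC=C)cc2OC(C)(C)CC(=O)c2c1C | intermediate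
19 | allyl (2Z)-3-[(7-allyloxy-2,2,5-trimethyl-4-oxochroman-6-yl)oxy]-4-[(tert-butyldimethylsilyloxy)methyl]-5-oxo-2-(prop-1-en-2-yl)penta-2,4-dienoate (dienylketene, not isolated) | O=C=C(CO[Si](C)(C)C(C)(C)C)/C(Oc1c(OCC=C)cc2OC(C)(C)CC(=O)c2c1C)=C(\C(C)=C)C(=O)OCC=C | intermediate
20 | allyl 2-[(7-allyloxy-2,2,5-trimethyl-4-oxochroman-6-yl)oxy]-3-[(tert-butyldimethylsilyloxy)methyl]-4-hydroxy-6-methylbenzoate | Cc1cc(O)c(CO[Si](C)(C)C(C)(C)C)c(Oc2c(OCC=C)cc3OC(C)(C)CC(=O)c3c2C)c1C(=O)OCC=C | intermediate
21 | 3-[(tert-butyldimethylsilyloxy)methyl]-4-hydroxy-2-[(7-hydroxy-2,2,5-trimethyl-4-oxochroman-6-yl)oxy]-6-methylbenzoic acid | Cc1cc(O)c(CO[Si](C)(C)C(C)(C)C)c(Oc2c(O)cc3OC(C)(C)CC(=O)c3c2C)c1C(=O)O | intermediate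
22 | depsidone silyl ether (mollicellin A with CH2OSi(CH3)2C(CH3)3 in place of CHO) | Cc1cc(O)c(CO[Si](C)(C)C(C)(C)C)c2c1C(=O)Oc1cc3c(c(C)c1O2)C(=O)CC(C)(C)O3 | intermediate
23 | benzylic alcohol (mollicellin A with CH2OH in place of CHO) | Cc1cc(O)c(CO)c2c1C(=O)Oc1cc3c(c(C)c1O2)C(=O)CC(C)(C)O3 | intermediate
24 | mollicellin A | Cc1cc(O)c(C=O)c2c1C(=O)Oc1cc3c(c(C)c1O2)C(=O)CC(C)(C)O3 | target

## Step count and least certain steps

Total: 13 steps. Longest linear sequence: 10 steps (1, 2, 3, 5, 6, 9, 10, 11, 12, 13). Steps 4, 7 and 8 are side branches.

**Step 9 (key step, proposed new method).** Three processes are most likely to divert it.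
- Closure of the first-formed zwitterion through the ester carbonyl oxygen and not through carbon, a hetero-(4+2) addition that the ester makes possible.
- Opening of 18 with the ester turned toward the ketene, followed by capture of the ketene by the ester oxygen. Torquoselectivity may favour this, because a vinyl group prefers outward rotation more strongly than an ester does.
- Loss of the ketene by dimerisation, or loss of the carbene by cyclopropanation of the allyl groups.

The fallback is the classical depsidone assembly. It uses known chemistry, gives up the benzannulation, sets out from 5 and comes back at 24.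
- Selective benzylation of 5 (benzyl bromide, KHCO3, DMF) gives 7-(benzyloxy)-6-hydroxy-2,2,5-trimethylchroman-4-one F1.
- Commercial 2,4-dihydroxy-6-methylbenzoic acid F2 is benzylated at the carboxylate and the non-chelated hydroxyl (benzyl bromide, K2CO3, DMF) to benzyl 4-(benzyloxy)-2-hydroxy-6-methylbenzoate F3, and the chelated hydroxyl is converted with (CF3SO2)2O and pyridine into benzyl 4-(benzyloxy)-2-methyl-6-(trifluoromethylsulfonyloxy)benzoate F4.
- Palladium-catalysed C–O coupling of F1 with F4 (Pd(OAc)2, 2-di-tert-butylphosphino-2',4',6'-triisopropylbiphenyl, K3PO4, toluene, 100 °C) gives benzyl 4-(benzyloxy)-2-[(7-benzyloxy-2,2,5-trimethyl-4-oxochroman-6-yl)oxy]-6-methylbenzoate F5.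
- Hydrogenolysis (H2, Pd/C, EtOAc) gives 4-hydroxy-2-[(7-hydroxy-2,2,5-trimethyl-4-oxochroman-6-yl)oxy]-6-methylbenzoic acid F6, and lactonisation as in step 11 gives the formyl-free depsidone F7.
- Rieche ortho-formylation (Cl2CHOCH3, TiCl4, CH2Cl2, 0 °C) gives 24. The carbon between the hydroxyl and the ether oxygen is the only ortho site where a second oxygen can chelate the titanium phenoxide; the other ortho carbon, between the hydroxyl and the methyl group, is the competing site, so this last step is the weak point of the fallback.

**Step 5.** The phenol of 6 has substituents on both sides, so the copper-mediated C–O bond formation may be slow enough for reductive loss of bromine from 8 or double substitution to compete. The base steps here and in step 6 can also open ring D.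

The fallback sets out from 6, comes back at 10, and avoids both the metal-mediated coupling and 9.
- Metal-free addition–elimination with trichloroethylene (K2CO3, DMF, 70 °C) gives 7-(allyloxy)-6-{[(E)-1,2-dichlorovinyl]oxy}-2,2,5-trimethylchroman-4-one F8.
- The ketone is masked in the flask as its lithium enolate (LiN(SiMe3)2, THF, −78 °C). n-BuLi (2.2 equiv) then brings about dehydrochlorination and chlorine–lithium exchange, and paraformaldehyde traps the acetylide to give 7-(allyloxy)-6-[(3-hydroxyprop-1-yn-1-yl)oxy]-2,2,5-trimethylchroman-4-one F9.
- Silylation (tert-butyldimethylsilyl chloride, imidazole, DMF) gives 10.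

**Step 11.** The acid of 21 has two ortho substituents and is activated slowly, so rearrangement of the activated ester to an N-acylurea, or acylation of the ring A phenol of a second molecule (oligomerisation), may overtake ring closure.

The fallback sets out from 20 and comes back at 23. It removes the competing nucleophile and uses a stronger acylating species.
- Silylation of the ring A phenol of 20 (tert-butyldimethylsilyl chloride, imidazole, DMF) gives the bis-silyl diallyl compound F10.
- Deallylation as in step 10 gives the bis-silyl hydroxy acid F11.
- The acid is converted under neutral conditions into its chloride (1-chloro-N,N,2-trimethylprop-1-en-1-amine, CH2Cl2) and closed with Et3N and DMAP at high dilution to the bis-silyl depsidone F12.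
- HF·pyridine removes both silyl groups to give 23.

**Step 2.** Acylation may occur in part at the carbon between the two hydroxyls of 3, giving an isomeric chromanone, and 3 may oxidise before it reacts.

The fallback sets out from 1 and comes back at 5. It makes the ring D bonds in a different order.
- Acetylation of 1 (AcOH, BF3·OEt2, 90 °C) gives 1-(2,4-dihydroxy-6-methylphenyl)ethan-1-one F13. Any symmetric 2,6-dihydroxy isomer is easily recognised and removed at this simple stage.
- Elbs oxidation (K2S2O8, aqueous NaOH) attacks the only free position para to a phenoxide and gives the aryl sulfate F14, which aqueous HCl hydrolyses to 1-(2,4,5-trihydroxy-6-methylphenyl)ethan-1-one F15.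
- Kabbe condensation with acetone (pyrrolidine, EtOH, reflux, argon) closes ring D to 5 with no regiochemical choice.

## Further compounds

F1 | step 9 | 7-(benzyloxy)-6-hydroxy-2,2,5-trimethylchroman-4-one | Cc1c(O)c(OCc2ccccc2)cc2OC(C)(C)CC(=O)c12
F2 | step 9 | 2,4-dihydroxy-6-methylbenzoic acid | Cc1cc(O)cc(O)c1C(=O)O
F3 | step 9 | benzyl 4-(benzyloxy)-2-hydroxy-6-methylbenzoate | Cc1cc(OCc2ccccc2)cc(O)c1C(=O)OCc1ccccc1
F4 | step 9 | benzyl 4-(benzyloxy)-2-methyl-6-(trifluoromethylsulfonyloxy)benzoate | Cc1cc(OCc2ccccc2)cc(OS(=O)(=O)C(F)(F)F)c1C(=O)OCc1ccccc1
F5 | step 9 | benzyl 4-(benzyloxy)-2-[(7-benzyloxy-2,2,5-trimethyl-4-oxochroman-6-yl)oxy]-6-methylbenzoate | Cc1cc(OCc2ccccc2)cc(Oc2c(OCc3ccccc3)cc3OC(C)(C)CC(=O)c3c2C)c1C(=O)OCc1ccccc1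
F6 | step 9 | 4-hydroxy-2-[(7-hydroxy-2,2,5-trimethyl-4-oxochroman-6-yl)oxy]-6-methylbenzoic acid | Cc1cc(O)cc(Oc2c(O)cc3OC(C)(C)CC(=O)c3c2C)c1C(=O)O
F7 | step 9 | formyl-free depsidone (mollicellin A with H in place of CHO) | Cc1cc(O)cc2c1C(=O)Oc1cc3c(c(C)c1O2)C(=O)CC(C)(C)O3
F8 | step 5 | 7-(allyloxy)-6-{[(E)-1,2-dichlorovinyl]oxy}-2,2,5-trimethylchroman-4-one | Cl/C=C(/Cl)Oc1c(OCC=C)cc2OC(C)(C)CC(=O)c2c1C
F9 | step 5 | 7-(allyloxy)-6-[(3-hydroxyprop-1-yn-1-yl)oxy]-2,2,5-trimethylchroman-4-one | OCC#COc1c(OCC=C)cc2OC(C)(C)CC(=O)c2c1C
F10 | step 11 | allyl 2-[(7-allyloxy-2,2,5-trimethyl-4-oxochroman-6-yl)oxy]-4-(tert-butyldimethylsilyloxy)-3-[(tert-butyldimethylsilyloxy)methyl]-6-methylbenzoate | Cc1cc(O[Si](C)(C)C(C)(C)C)c(CO[Si](C)(C)C(C)(C)C)c(Oc2c(OCC=C)cc3OC(C)(C)CC(=O)c3c2C)c1C(=O)OCC=C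
F11 | step 11 | 4-(tert-butyldimethylsilyloxy)-3-[(tert-butyldimethylsilyloxy)methyl]-2-[(7-hydroxy-2,2,5-trimethyl-4-oxochroman-6-yl)oxy]-6-methylbenzoic acid | Cc1cc(O[Si](C)(C)C(C)(C)C)c(CO[Si](C)(C)C(C)(C)C)c(Oc2c(O)cc3OC(C)(C)CC(=O)c3c2C)c1C(=O)O
F12 | step 11 | bis-silyl depsidone (23 with both hydroxyls as tert-butyldimethylsilyl ethers) | Cc1cc(O[Si](C)(C)C(C)(C)C)c(CO[Si](C)(C)C(C)(C)C)c2c1C(=O)Oc1cc3c(c(C)c1O2)C(=O)CC(C)(C)O3
F13 | step 2 | 1-(2,4-dihydroxy-6-methylphenyl)ethan-1-one | CC(=O)c1c(C)cc(O)cc1O
F14 | step 2 | potassium 3-acetyl-4,6-dihydroxy-2-methylphenyl sulfate | CC(=O)c1c(C)c(OS(=O)(=O)[O-])c(O)cc1O.[K+]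
F15 | step 2 | 1-(2,4,5-trihydroxy-6-methylphenyl)ethan-1-one | CC(=O)c1c(C)c(O)c(O)cc1O
A1 | alternative 1 | benzyl (7-methoxy-1,5-dimethyl-9-oxo-9H-xanthen-3-yl) carbonate | Cc1cc(OC(=O)OCc2ccccc2)cc2oc3c(C)cc(OC)cc3c(=O)c12
A2 | alternative 1 | benzyl (8-methoxy-1,6-dimethyl-11-oxo-11H-dibenzo[b,e][1,4]dioxepin-3-yl) carbonate | Cc1cc(OC(=O)OCc3ccccc3)cc2c1C(=O)Oc1cc(OC)cc(C)c1O2
A3 | alternative 2 | 6-{[3-(ethynyldiisopropylsilyloxy)prop-1-yn-1-yl]oxy}-2,2,5-trimethyl-4-oxochroman-7-yl but-2-ynoate | C#C[Si](C(C)C)(C(C)C)OCC#COc1c(OC(=O)C#CC)cc2OC(C)(C)CC(=O)c2c1C
A4 | alternative 2 | depsidone with a diisopropyl-oxasilole fused across the future hydroxyl and formyl carbons of ring A | Cc1cc2c(CO[Si]2(C(C)C)C(C)C)c2c1C(=O)Oc1cc3OC(C)(C)CC(=O)c3c(C)c1O2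
A5 | alternative 3 | 6-hydroxy-2,2,5-trimethyl-4-oxochroman-7-yl 6-methyl-2,4-dioxocyclohexane-1-carboxylate (epimers at the ester-bearing carbon) | CC1CC(=O)CC(=O)C1C(=O)Oc1cc2OC(C)(C)CC(=O)c2c(C)c1O
A6 | alternative 3 | ring B-closed vinylogous ester with ring A at the dihydro level (racemic trans, one enantiomer drawn) | C[C@@H]1CC(=O)C=C2Oc3c(C)c4C(=O)CC(C)(C)Oc4cc3OC(=O)[C@@H]12
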